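- Take 44%, the top of target in the eta run, as the share target keeps of dissolved solid substrate.

| flask | solid substrate | remark | time |
|---|---|---|---|
| eta | 0.0021 M | run made earlier |  |
| gamma | 0.033 M | run made earlier |  |
| midnight | 0.040 M |  | 2.0 min |
| summer | 0.015 M |  | 2.0 min |
| noon | 0.010 M |  | 2.0 min |
| dawn | 0.0025 M |  | 2.0 min |
| spring | 0.0050 M |  | 2.0 min |
| dusk | 0.0060 M |  | 2.0 min |

| run | time / s | target / % |
|---|---|---|
| eta | 20.0 | 14 |
| eta | 40.0 | 31 |
| eta | 60.0 | 43 |
| eta | 80.0 | 44 |
| eta | 90.0 | 43 |
| eta | 120 | 41 |
| gamma | 10.0 | 0 |
| gamma | 25.0 | 0 |
| gamma | 40.0 | 1 |
| gamma | 60.0 | 2 |
| gamma | 90.0 | 2 |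
| gamma | 120 | 8 |

(standard deviation of a reading: 1.5 percentage points)

- a species is counted by the solid substrate in it: one self-condensation product counts as two
- given per volume of solution although it is solid: solid substrate
- on the list of suspects stand: starting material <-> target; starting material <-> isomer of the product; starting material <-> third isomer; solid substrate <-> starting material; 2 starting material -> self-condensation product
- at the start none of the solid substrate is in solution
- what has only dissolved of solid substrate counts as not reacted

* ranking by amount of target, in percent of the solid substrate charged, from high to low, at 2.0 min (midnight / summer / noon / dawn / spring / dusk)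
* the same order at 25 s (midnight / summer / noon / dawn / spring / dusk)
* the amount of target, in percent of the solid substrate charged of the flask you put first, at 2.0 min
* the amount of target, in percent of the solid substrate charged of the flask you put last, at 2.0 min

- Read the feed next. Eta holds 43% at 60.0 s, so target grows at 0.0150 mM/s, and dividing by that share gives a dissolving rate F of 0.0342 mM/s.
- Fold the givens into the charge number B = c(solid substrate)/(F·t), the charge over what the feed delivers by that time; for noon at 2.0 min it is 2.44.
- Read it as a crossing, holding F and the share fixed. Above one, dissolving is the rate-limiting step and target is the share divided by B; below one, the charge is in and target sits at the share.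
- Test it on gamma, a larger charge than eta. It gives 5.47% at 120 s against a reading of 8%, and 4.10% at 90.0 s against 2%. The misses go opposite ways, with a scatter of 1.5 percentage points, so keep one number.
- Commit. Dawn, the smallest charge, has B = 0.609, below one, so expect 44%. Midnight has 9.75, so expect 4.51%. At 25 s even dawn stands at 2.92, above one, so percent follows the inverse charge and the order holds.
- The forecast says dawn > spring > dusk > noon > summer > midnight at 2.0 min and dawn > spring > dusk > noon > summer > midnight at 25 s, with 40% and 4.5%, because “dissolution is a fixed rate”; its top lies below mine.
- The flasks give dawn > spring > dusk > noon > summer > midnight at 2.0 min and dawn > spring > dusk > noon > summer > midnight at 25 s, with dawn at 44.0% and midnight at 4.08%.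

    starting material ⇌ target (K = 5.10, k = 0.405 /s)
    starting material ⇌ isomer of the product (K = 4.80, k = 0.164 /s)
    starting material ⇌ third isomer (K = 0.870, k = 0.397 /s)
    solid substrate ⇌ starting material, rate k4*(cs4 - [starting material]) while solid is left; crystals form when [starting material] > cs4 (solubility = 6.00 mM, k = 0.00520 /s)
    2 starting material → self-condensation product (k = 0.334 /M/s)

- In midnight, starting material and target relax together with a half-life of 1.43 s, far shorter than the 2.0 min asked. Solid substrate there still stands at 90.9% at 2.00 min, beside 0.878% starting material and 4.08% target. Carry the number to summer at 25 s: B is 17.5, which gives 2.51%, and the flask holds 2.43%.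

The readings were generated by integration with constants of no real substance; scatter was added.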